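**Retrosynthetic overview**
1. Target locants: ring C1 (quaternary carbinol carbon, carries the exocyclic C7H2OBz), C2 (CHOH), C3 (CHOBz), C4 and C5 (CH2), C6 (CHOH). The end game is bis-benzoylation and global debenzylation of a tri-O-benzyl diol; the C3 hydroxyl comes from anti-hydroboration of a C3=C4 alkene and C7 from reduction of a carboxyl on C1.
2. Key disconnection C1–C2: the array HO2C7–C1(OR)–C2(OR)–C3=C4 is a 2,3-dialkoxypent-4-enoic acid, the retron of a glycolate Ireland–Claisen rearrangement. Because C4 is tied back to C1 through C5–C6, the allyl ester is a δ-lactone (ring O on C4, carbonyl C7) carrying an (E)-C3H=C2H–OBn arm, so the rearrangement is a ring contraction, lactone to cyclohexene, that sets the quaternary C1 and C2 from the one lactone carbinol centre.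
3. The lactone comes from reduction/lactonisation of an (E)-β-benzyloxy enone δ-keto ester, made from a ynone and benzyl alcohol. The ynone acid comes from Jones oxidation of the diol formed by ethynyl Grignard addition to 3,4-di-O-benzyl-2-deoxy-D-threo-pentose (from D-xylal), which supplies C6.
4. Ring order: the pyranoid glycal is opened to a chain, the δ-lactone is closed (step 7), and the cyclohexene is formed from it (step 8, the only carbocycle-forming event).

Key step: step 8

Remark: the sugar C-4 centre becomes the lactone α-carbon, whose configuration is erased on enolisation and reset in the key step, so only the sugar C-3 centre (C6 of the target) has to come from the chiral pool.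

**Route**

Step 1
Reactants: 1 3,4-di-O-acetyl-D-xylal [(3R,4R)-3,4-dihydro-2H-pyran-3,4-diyl diacetate]
Product: 2 3,4-di-O-benzyl-D-xylal [(3R,4R)-3,4-bis(benzyloxy)-3,4-dihydro-2H-pyran]
Conditions: BnBr, powdered KOH, Bu4NI (cat.), THF, 50 °C
Reagents that add atoms: benzyl bromide BrCc1ccccc1
Why: One-pot saponification and Williamson etherification is routine for acetylated glycals, whose enol ether is stable to base, and no stereocentre is touched.

Step 2
Reactants: 2 3,4-di-O-benzyl-D-xylal
Product: 3 3,4-di-O-benzyl-2-deoxy-D-threo-pentopyranose [(4R,5R)-4,5-bis(benzyloxy)oxan-2-ol, anomeric mixture]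
Conditions: PPh3·HBr (5 mol%), H2O, THF, rt
Reagents that add atoms: water O
Why: Mild acid-catalysed Markovnikov hydration of the glycal enol ether should give the 2-deoxy lactol without touching the benzyl ethers, and the new anomeric centre is inconsequential.

Step 3
Reactants: 3 3,4-di-O-benzyl-2-deoxy-D-threo-pentopyranose; 4 ethynylmagnesium bromide
Product: 5 (2R,3R)-2,3-bis(benzyloxy)hept-6-yne-1,5-diol (both C5 epimers)
Conditions: THF, 0 °C to rt (4 equiv of 4); aq. NH4Cl
Reagents that add atoms: none
Why: Grignard addition to the open-chain aldehyde form of the magnesium lactolate should give the diol, and the epimeric mixture at the new carbinol is irrelevant because that centre is oxidised in step 4.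

Step 4
Reactants: 5 (2R,3R)-2,3-bis(benzyloxy)hept-6-yne-1,5-diol
Product: 6 (2S,3R)-2,3-bis(benzyloxy)-5-oxohept-6-ynoic acid
Conditions: CrO3, H2SO4, H2O/acetone, 0 °C
Reagents that add atoms: water O
Why: Jones oxidation should convert the activated propargylic carbinol into the ynone faster than the primary alcohol is oxidised, so no lactol can be trapped as a lactone, and the primary alcohol then passes through the aldehyde hydrate to the acid while benzyl ethers survive at 0 °C.

Step 5
Reactants: 6 (2S,3R)-2,3-bis(benzyloxy)-5-oxohept-6-ynoic acid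
Product: 7 methyl (2S,3R)-2,3-bis(benzyloxy)-5-oxohept-6-ynoate
Conditions: MeI, KHCO3, DMF, rt
Reagents that add atoms: iodomethane CI
Why: Carboxylate O-alkylation under bicarbonate buffering is mild enough for the terminal ynone and for the β-benzyloxy ketone, which should not undergo E1cB loss of benzyl alkoxide.

Step 6
Reactants: 7 methyl (2S,3R)-2,3-bis(benzyloxy)-5-oxohept-6-ynoate; 8 benzyl alcohol
Product: 9 methyl (2S,3R,6E)-2,3,7-tris(benzyloxy)-5-oxohept-6-enoate
Conditions: PMe3 (10 mol%), CH2Cl2, 0 °C to rt
Reagents that add atoms: none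
Why: Phosphine-catalysed oxa-Michael addition of an alcohol to a terminal ynone should give the thermodynamically favoured (E)-β-alkoxy enone, which fixes the enol ether geometry that step 8 translates into a stereocentre.

Step 7
Reactants: 9 methyl (2S,3R,6E)-2,3,7-tris(benzyloxy)-5-oxohept-6-enoate
Product: 11 (3S,4R,6S)-3,4-bis(benzyloxy)-6-[(E)-2-(benzyloxy)ethenyl]oxan-2-one, via hydroxy ester 10 (not isolated)
Conditions: (R)-2-methyl-CBS-oxazaborolidine (0.2 equiv), catecholborane, toluene, −78 to −40 °C; MeOH, aq. NaHCO3 work-up; then DBU (10 mol%), 4 Å MS, toluene, rt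
Reagents that add atoms: none
Why: In the Corey–Bakshi–Shibata reduction the alkenyl group acts as the large and the CH2 group as the small substituent, so the (R)-catalyst should deliver the (5S)-alcohol under reagent control, and base-catalysed 6-exo-trig transesterification then closes the δ-lactone with the new centre trans to the 4-benzyloxy group, without acid that would ionise the γ-alkoxy allylic system.

Step 8
Reactants: 11 (3S,4R,6S)-3,4-bis(benzyloxy)-6-[(E)-2-(benzyloxy)ethenyl]oxan-2-one
Product: 14 (1S,2S,6R)-1,2,6-tris(benzyloxy)cyclohex-3-ene-1-carboxylic acid, via silyl ketene acetal 12 (not isolated), via trimethylsilyl ester 13 (not isolated)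
Conditions: Me3SiCl/Et3N (premixed), LiN(SiMe3)2, THF, −78 °C; then rt to 50 °C; aq. NaHCO3, then citric acid
Reagents that add atoms: none
Why: LiN(SiMe3)2 removes the single α-hydrogen of lactone 11 and the Me3SiCl already present O-silylates the enolate at once to the endocyclic silyl ketene acetal 12, which undergoes a [3,3]-sigmatropic shift to silyl ester 13 (hydrolysed on work-up); the closest known reaction type is the Ireland–Claisen ring contraction of 6-alkenyl δ-lactones to cyclohex-3-enecarboxylic acids, together with glycolate (α-alkoxy) Ireland–Claisen rearrangements and those of glycal esters, whose allyl terminus also carries oxygen. The cyclohexene is closed by pericyclic C–C bond formation between the ketene acetal α-carbon and the enol ether terminus while the lactone C–O bond breaks, so the mode of closure is a suprafacial six-electron ring contraction (δ-lactone to carbocycle, the carboxyl extruded as a substituent) and not a polar exo or endo cyclisation. Because the ketene acetal is endocyclic, the two-carbon tether between its α-carbon and the carbinol carbon allows only a boat transition state (a bicyclo[2.2.2]-like array). The quaternary centre is controlled by the lactone carbinol centre (6S): the alkenyl arm can bond only on the lactone face on which it stands, and since that arm is trans to the 4-benzyloxy group the carboxyl ends cis and the tertiary benzyloxy group trans to that neighbouring benzyloxy group (chirality transfer from C–O to C–C). The second new centre is controlled by the E geometry of the enol ether, which in the enforced boat places its benzyloxy group cis to the carboxyl, that is trans to the tertiary benzyloxy group. The step needs O-silylation and rearrangement to outrun β-elimination of the 4-benzyloxy group from the enolate, which is secured by the internal Me3SiCl quench at −78 °C, by the poor leaving group that can sit equatorial in the 3,4-trans lactone, and by the donor oxygen on the allyl terminus, which should let the shift run near room temperature.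

Step 9
Reactants: 14 (1S,2S,6R)-1,2,6-tris(benzyloxy)cyclohex-3-ene-1-carboxylic acid
Product: 15 [(1S,2S,6R)-1,2,6-tris(benzyloxy)cyclohex-3-en-1-yl]methanol
Conditions: LiAlH4, THF, 0 °C to reflux
Reagents that add atoms: none
Why: LiAlH4 reduction of the hindered carboxylic acid should give the primary alcohol while the isolated alkene and the benzyl ethers are inert.

Step 10
Reactants: 15 [(1S,2S,6R)-1,2,6-tris(benzyloxy)cyclohex-3-en-1-yl]methanol
Product: 16 (1R,2S,3S,4R)-2,3,4-tris(benzyloxy)-3-(hydroxymethyl)cyclohexan-1-ol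
Conditions: 9-BBN (3 equiv), THF, rt to 50 °C; then NaOH, H2O2, 0 °C
Reagents that add atoms: hydrogen peroxide OO
Why: Hydroboration–oxidation of a cyclic allylic ether should place boron on the alkene carbon next to the benzyloxy-bearing carbon (inductive control) and anti to that benzyloxy group, so the new hydroxyl is trans to the neighbouring OBn, and the primary alcohol, bound as a B–O borinate without B–H, cannot deliver boron to the wrong face.

Step 11
Reactants: 16 (1R,2S,3S,4R)-2,3,4-tris(benzyloxy)-3-(hydroxymethyl)cyclohexan-1-ol; 17 benzoyl chloride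
Product: 18 [(1S,2S,3R,6R)-3-(benzoyloxy)-1,2,6-tris(benzyloxy)cyclohexyl]methyl benzoate
Conditions: 17 (2.5 equiv), pyridine, DMAP (cat.), CH2Cl2, 0 °C to rt
Reagents that add atoms: benzoyl chloride (second equivalent of 17) O=C(Cl)c1ccccc1
Why: DMAP-catalysed acylation with two equivalents of benzoyl chloride, one consumed per hydroxyl, should esterify the only two free hydroxyls (one primary, one secondary) with retention of configuration.

Step 12
Reactants: 18 [(1S,2S,3R,6R)-3-(benzoyloxy)-1,2,6-tris(benzyloxy)cyclohexyl]methyl benzoate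
Product: 19 [(1S,2S,3R,6R)-3-(benzoyloxy)-1,2,6-trihydroxycyclohexyl]methyl benzoate (CNP0264996.1)
Conditions: H2 (1 atm), Pd(OH)2/C, EtOAc/EtOH, rt
Reagents that add atoms: none
Why: Hydrogenolysis should cleave the two secondary and the tertiary benzyl ethers under neutral conditions that leave the benzoates in place and do not promote acyl migration.

**Compound list**
1 | 3,4-di-O-acetyl-D-xylal, (3R,4R)-3,4-dihydro-2H-pyran-3,4-diyl diacetate | O1C=C[C@@H](OC(C)=O)[C@H](OC(C)=O)C1 | starting material
2 | 3,4-di-O-benzyl-D-xylal, (3R,4R)-3,4-bis(benzyloxy)-3,4-dihydro-2H-pyran | O1C=C[C@@H](OCc2ccccc2)[C@H](OCc2ccccc2)C1 | intermediate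
3 | 3,4-di-O-benzyl-2-deoxy-D-threo-pentopyranose, (4R,5R)-4,5-bis(benzyloxy)oxan-2-ol | OC1C[C@@H](OCc2ccccc2)[C@H](OCc2ccccc2)CO1 | intermediate
4 | ethynylmagnesium bromide | C#C[Mg]Br | starting material
5 | (2R,3R)-2,3-bis(benzyloxy)hept-6-yne-1,5-diol (C5 epimers) | C#CC(O)C[C@@H](OCc1ccccc1)[C@H](OCc1ccccc1)CO | intermediate
6 | (2S,3R)-2,3-bis(benzyloxy)-5-oxohept-6-ynoic acid | C#CC(=O)C[C@@H](OCc1ccccc1)[C@H](OCc1ccccc1)C(=O)O | intermediate
7 | methyl (2S,3R)-2,3-bis(benzyloxy)-5-oxohept-6-ynoate | C#CC(=O)C[C@@H](OCc1ccccc1)[C@H](OCc1ccccc1)C(=O)OC | intermediate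
8 | benzyl alcohol | OCc1ccccc1 | starting material
9 | methyl (2S,3R,6E)-2,3,7-tris(benzyloxy)-5-oxohept-6-enoate | O=C(/C=C/OCc1ccccc1)C[C@@H](OCc1ccccc1)[C@H](OCc1ccccc1)C(=O)OC | intermediate
10 | methyl (2S,3R,5S,6E)-2,3,7-tris(benzyloxy)-5-hydroxyhept-6-enoate | O[C@H](/C=C/OCc1ccccc1)C[C@@H](OCc1ccccc1)[C@H](OCc1ccccc1)C(=O)OC | intermediate
11 | (3S,4R,6S)-3,4-bis(benzyloxy)-6-[(E)-2-(benzyloxy)ethenyl]oxan-2-one | O=C1O[C@H](/C=C/OCc2ccccc2)C[C@@H](OCc2ccccc2)[C@@H]1OCc1ccccc1 | intermediate
12 | {[(4R,6S)-3,4-bis(benzyloxy)-6-[(E)-2-(benzyloxy)ethenyl]-5,6-dihydro-4H-pyran-2-yl]oxy}trimethylsilane | C[Si](C)(C)OC1=C(OCc2ccccc2)[C@H](OCc2ccccc2)C[C@@H](/C=C/OCc2ccccc2)O1 | intermediate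
13 | trimethylsilyl (1S,2S,6R)-1,2,6-tris(benzyloxy)cyclohex-3-ene-1-carboxylate | C[Si](C)(C)OC(=O)[C@]1(OCc2ccccc2)[C@H](OCc2ccccc2)CC=C[C@@H]1OCc1ccccc1 | intermediate
14 | (1S,2S,6R)-1,2,6-tris(benzyloxy)cyclohex-3-ene-1-carboxylic acid | OC(=O)[C@]1(OCc2ccccc2)[C@H](OCc2ccccc2)CC=C[C@@H]1OCc1ccccc1 | intermediate
15 | [(1S,2S,6R)-1,2,6-tris(benzyloxy)cyclohex-3-en-1-yl]methanol | OC[C@]1(OCc2ccccc2)[C@H](OCc2ccccc2)CC=C[C@@H]1OCc1ccccc1 | intermediate
16 | (1R,2S,3S,4R)-2,3,4-tris(benzyloxy)-3-(hydroxymethyl)cyclohexan-1-ol | OC[C@]1(OCc2ccccc2)[C@H](OCc2ccccc2)CC[C@@H](O)[C@@H]1OCc1ccccc1 | intermediate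
17 | benzoyl chloride | O=C(Cl)c1ccccc1 | starting material
18 | [(1S,2S,3R,6R)-3-(benzoyloxy)-1,2,6-tris(benzyloxy)cyclohexyl]methyl benzoate | O=C(OC[C@]1(OCc2ccccc2)[C@H](OCc2ccccc2)CC[C@@H](OC(=O)c2ccccc2)[C@@H]1OCc1ccccc1)c1ccccc1 | intermediate
19 | [(1S,2S,3R,6R)-3-(benzoyloxy)-1,2,6-trihydroxycyclohexyl]methyl benzoate | O=C(OC[C@]1(O)[C@H](O)CC[C@@H](OC(=O)c2ccccc2)[C@@H]1O)c1ccccc1 | target

**Step count and risks**

Total step count: 12. Longest linear sequence: 12 steps (from 1).

Steps most likely to fail:

Step 8. β-Elimination of benzyl alkoxide from the lithium lactone enolate may compete with O-silylation, or the doubly activated allylic C–O bond may ionise before the sigmatropic shift. An enolate-free variant at the aldehyde oxidation level would set out from 11. Reduction with i-Bu2AlH (toluene, −78 °C) should give the lactol (3S,4R,6S)-3,4-bis(benzyloxy)-6-[(E)-2-(benzyloxy)ethenyl]oxan-2-ol F1. Dehydration (MsCl, Et3N, then DBU) should give the cyclic enol ether (2S,4R)-4,5-bis(benzyloxy)-2-[(E)-2-(benzyloxy)ethenyl]-3,4-dihydro-2H-pyran F2. Thermal Claisen rearrangement of this allyl vinyl ether (o-dichlorobenzene, trace Et3N, about 170 °C) goes through the same enforced boat with the same stereochemical course and should give (1S,2S,6R)-1,2,6-tris(benzyloxy)cyclohex-3-ene-1-carbaldehyde F3. NaBH4 reduction then comes back to the route at 15.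

Step 7. The vinylogous-ester carbonyl may be too unreactive or show eroded facial selectivity in the oxazaborolidine reduction, and the γ-alkoxy allylic alcohol may undergo allylic transposition during lactonisation. The alternative sets the carbinol centre on the robust ynone and installs the enol ether last; it sets out from 7. Reduction with (S)-Alpine-Borane (B-isopinocampheyl-9-BBN, THF, rt) should give methyl (2S,3R,5S)-2,3-bis(benzyloxy)-5-hydroxyhept-6-ynoate F4. Lactonisation (PPTS, toluene, 60 °C) should give (3S,4R,6S)-3,4-bis(benzyloxy)-6-ethynyloxan-2-one F5. syn-Hydroboration with pinacolborane and Cp2Zr(H)Cl (cat.) should give (3S,4R,6S)-3,4-bis(benzyloxy)-6-[(E)-2-(4,4,5,5-tetramethyl-1,3,2-dioxaborolan-2-yl)ethenyl]oxan-2-one F6. A stereoretentive Chan–Lam-type coupling with benzyl alcohol (Cu(OAc)2, Et3N, rt) then comes back to the route at 11.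

Step 10. Steric control may override the inductive effect of the allylic benzyloxy group, so that boron goes to the remote alkene carbon. The alternative sets out from 15. Epoxidation with dimethyldioxirane (acetone, 0 °C) anti to the allylic benzyloxy group should give [(1R,2S,3S,4R,6R)-2,3,4-tris(benzyloxy)-7-oxabicyclo[4.1.0]heptan-3-yl]methanol F7. LiAlH4 (THF) should open the epoxide trans-diaxially at the carbon remote from the benzyloxy-bearing carbon, which comes back to the route at 16.

**Further compounds**
F1 | step 8 | (3S,4R,6S)-3,4-bis(benzyloxy)-6-[(E)-2-(benzyloxy)ethenyl]oxan-2-ol | OC1O[C@H](/C=C/OCc2ccccc2)C[C@@H](OCc2ccccc2)[C@@H]1OCc1ccccc1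
F2 | step 8 | (2S,4R)-4,5-bis(benzyloxy)-2-[(E)-2-(benzyloxy)ethenyl]-3,4-dihydro-2H-pyran | C1=C(OCc2ccccc2)[C@H](OCc2ccccc2)C[C@@H](/C=C/OCc2ccccc2)O1
F3 | step 8 | (1S,2S,6R)-1,2,6-tris(benzyloxy)cyclohex-3-ene-1-carbaldehyde | O=C[C@]1(OCc2ccccc2)[C@H](OCc2ccccc2)CC=C[C@@H]1OCc1ccccc1
F4 | step 7 | methyl (2S,3R,5S)-2,3-bis(benzyloxy)-5-hydroxyhept-6-ynoate | C#C[C@@H](O)C[C@@H](OCc1ccccc1)[C@H](OCc1ccccc1)C(=O)OC
F5 | step 7 | (3S,4R,6S)-3,4-bis(benzyloxy)-6-ethynyloxan-2-one | O=C1O[C@H](C#C)C[C@@H](OCc2ccccc2)[C@@H]1OCc1ccccc1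
F6 | step 7 | (3S,4R,6S)-3,4-bis(benzyloxy)-6-[(E)-2-(4,4,5,5-tetramethyl-1,3,2-dioxaborolan-2-yl)ethenyl]oxan-2-one | O=C1O[C@H](/C=C/B2OC(C)(C)C(C)(C)O2)C[C@@H](OCc2ccccc2)[C@@H]1OCc1ccccc1
F7 | step 10 | [(1R,2S,3S,4R,6R)-2,3,4-tris(benzyloxy)-7-oxabicyclo[4.1.0]heptan-3-yl]methanol | OC[C@]1(OCc2ccccc2)[C@H](OCc2ccccc2)C[C@H]2O[C@H]2[C@@H]1OCc1ccccc1
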